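Readings and results were computed with made-up constants, and the scatter is random.

Before you choose a charge for the most ring in percent, decide to count how many solution-fills that charge holds, as you would count tank turnovers.

| flask | solid substrate | temperature | remark | time |
|---|---|---|---|---|
| ash | 22 mM | 35 °C | run made earlier |  |
| Sunday's | 5.0 mM | 55 °C |  | 5.0 min |
| Wednesday's | 5.0 mM | 35 °C |  | 5.0 min |
| Thursday's | 20 mM | 35 °C |  | 5.0 min |
| Monday's | 20 mM | 55 °C |  | 5.0 min |

ash run (percent of the solid substrate charged)

| time / min | ring / % | solid substrate / % |
|---|---|---|
| 0.250 | 1.0 | 87.7 |
| 0.500 | 0.9 | 81.5 |
| 1.33 | 2.8 | 72.6 |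
| 3.00 | 7.4 | 63.3 |

(each reading ± 0.5 percentage points)

1. all flasks from highest to lowest amount of ring, in percent of the solid substrate charged, at 5.0 min (Sunday's / Wednesday's / Thursday's / Monday's)
2. the same order at 1.0 min (Sunday's / Wednesday's / Thursday's / Monday's)
3. the amount of ring, in percent of the solid substrate charged of the flask you put first, at 5.0 min
4. the amount of ring, in percent of the solid substrate charged of the flask you put last, at 5.0 min

- given per volume of solution although it is solid: solid substrate
- at the start none of the solid substrate is in solution
- what has only dissolved of solid substrate counts as not reacted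
- the earlier runs do not show what temperature does; that part of a forecast is a guess

Read the solid column down the table. Its first row is at 87.7 % after 0.250 min, a pace of 0.492 /min of the charge, but between the last two rows it falls at 0.0557 /min, which is slower. Draw that slow line back to the start and it says the ash charge lost 20.0 % in a first rush. That is the gulp, the amount a solution takes up at once, here, as a reading that carries the scatter of these rows, 4.40 mM, a working stand-in for the solubility. The count of a flask is its charge over the gulp.

My own reckoning, for 35 °C, is this. Wednesday's counts 1.14 gulps, so 88.0 % of its charge goes in with the rush, while Thursday's counts 4.55, so 22.0 % does. With the ash drain, taken as the same absolute flow, I estimate the solid of Thursday's at 47.4 % at 5.0 min. While solid stands, I expect flasks of equal time and temperature to hold ring worth the same number of gulps, so its percentage falls as one over the count. For the hot flasks I have no count.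

The forecast gives Sunday's > Monday's > Wednesday's > Thursday's at 5.0 min and Sunday's > Monday's > Wednesday's > Thursday's at 1.0 min, with 60 % and 14 % at the ends, on the ground that at the small charge “a larger fraction can dissolve and react”. It calls the temperature effect a guess.

The flasks give Wednesday's > Sunday's > Monday's > Thursday's at 5.0 min, from 31.9 % down to 11.4 %, and Sunday's > Monday's > Wednesday's > Thursday's at 1.0 min. So first place goes to Wednesday's, not the forecast's Sunday's: Sunday's has 35.9 % at 1.0 min but 22.3 % at 5.0 min, beside 44.2 % side product. Thursday's, with 50.7 % still solid, holds ring worth 0.518 gulps.

    starting material ⇌ ring (K = 1.60, k = 0.150 /min, Ea = 96.0 kJ/mol, ΔH = −26.0 kJ/mol)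
    2 starting material → open dimer (k = 3.50 /M/min, Ea = 44.0 kJ/mol)
    solid substrate ⇌ starting material, rate k3*(cs3 - [starting material]) while solid is left; crystals form when [starting material] > cs3 (solubility = 5.60 mM, k = 2.60 /min)
    starting material + ring → side product (k = 24.0 /M/min, Ea = 52.0 kJ/mol)
    (constants at 35 °C)

Take the neighbour of Thursday's charged with 80 mM, at the same time and temperature: it counts 18.2 gulps, so the same ring makes 2.85 % of its charge. The computed flask gives 2.85 %, with 87.7 % still solid.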